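The plan rests on opening ring A at its C1–C6 bond instead of at the depside C–O bond. In the target the ester carbonyl on ring A C1 is wedged between C2–OMe and C6–CH3, so acylating the ring B phenol (O on C4') with the finished acid would be slow. The ester is therefore made from an unhindered acylketene while the six ring A carbons are still a chain. The precursor 17 is the protected ring B aryl ester of 4-(benzyloxymethyl)-3,5,7-trioxooctanoic acid. One base-triggered aldol condensation then joins chain C2 to the C7 ketone, loses water and aromatises, giving ring A with the hindered depside link already installed.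

Key step: step 10

Remark: ring A is numbered C1 (depside carbonyl), C2 (O), C3 (CH2O arm), C4 (O), C5 (H), C6 (CH3); ring B runs from C1' (carboxyl) with the depside oxygen on C4'; open chains use octanoate numbering (chain C2 becomes ring C1, chain C7 becomes ring C6); the target has no stereocentre, and the one centre in 9, 10, 16 and 17 is enolisable, so these are taken as racemic tautomer mixtures.

Step 1
Reactants: 1 2,2,6-trimethyl-4H-1,3-dioxin-4-one; 2 benzyl chloromethyl ether
Product: 4 6-[2-(benzyloxy)ethyl]-2,2-dimethyl-4H-1,3-dioxin-4-one, via lithium dienolate 3 (not isolated)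
Conditions: LiN(iPr)2 (1.05 equiv), THF/DMPU, −78 °C, 45 min; then 2 (1.0 equiv), −78 to −40 °C
Reagents that add atoms: none
Why: Vinylogous enolate alkylation, in which the cross-conjugated dienolate 3 reacts at its exocyclic γ-carbon when a dipolar cosolvent and a very reactive chloromethyl ether are used, so the C–C bond should form at low temperature before the dienolate decays.

Step 2
Reactants: 5 ethyl 2-(2-methyl-1,3-dioxolan-2-yl)acetate
Product: 6 2-(2-methyl-1,3-dioxolan-2-yl)acetic acid
Conditions: NaOH (1.2 equiv), THF/H2O, rt; then cold 1 M HCl to pH 4, 0 °C, immediate extraction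
Reagents that add atoms: sodium hydroxide, [Na+].[OH-]
Why: Ester saponification leaves the base-stable dioxolane untouched, and a brief cold acidification frees the acid without opening the ketal.

Step 3
Reactants: 4 6-[2-(benzyloxy)ethyl]-2,2-dimethyl-4H-1,3-dioxin-4-one; 6 2-(2-methyl-1,3-dioxolan-2-yl)acetic acid
Product: 9 6-[1-(benzyloxy)-4-(2-methyl-1,3-dioxolan-2-yl)-3-oxobutan-2-yl]-2,2-dimethyl-4H-1,3-dioxin-4-one, via acyl imidazolide 7 (not isolated), via lithium dienolate 8 (not isolated)
Conditions: flask A: 6, CDI (1.05 equiv), THF, rt, 1 h; flask B: 4, LiN(SiMe3)2 (3.1 equiv), THF, −78 °C, 30 min; A into B, −78 °C, 2 h; AcOH quench at −78 °C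
Reagents that add atoms: none
Why: Crossed Claisen-type γ-C-acylation of a dioxinone dienolate by an acyl imidazolide, in which the extra base absorbs the imidazole N–H and the acidic proton of the product, the constant −78 °C lets 8 acylate before it can lose benzyl oxide, and the new chain C4 centre forms racemic and stays enolisable until step 10 erases it.

Step 4
Reactants: 9 6-[1-(benzyloxy)-4-(2-methyl-1,3-dioxolan-2-yl)-3-oxobutan-2-yl]-2,2-dimethyl-4H-1,3-dioxin-4-one
Product: 10 6-[1-(benzyloxy)-3,5-dioxohexan-2-yl]-2,2-dimethyl-4H-1,3-dioxin-4-one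
Conditions: TsOH·H2O (0.2 equiv), acetone/H2O 20:1, rt to 40 °C
Reagents that add atoms: water, O
Why: Acid-catalysed ketal hydrolysis, with acetone as solvent holding the dioxinone acetonide in place by mass action while the dioxolane is released, and with the benzyl ether inert to catalytic TsOH.

Step 5
Reactants: 11 2,4-dihydroxy-3,6-dimethylbenzoic acid (3-methylorsellinic acid)
Product: 12 benzyl 2,4-dihydroxy-3,6-dimethylbenzoate
Conditions: BnBr (1.05 equiv), KHCO3 (1.2 equiv), DMF, rt to 40 °C
Reagents that add atoms: benzyl bromide, BrCc1ccccc1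
Why: Carboxylate O-alkylation (SN2), since KHCO3 ionises only the carboxylic acid and both phenols stay protonated.

Step 6
Reactants: 12 benzyl 2,4-dihydroxy-3,6-dimethylbenzoate
Product: 13 benzyl 2-hydroxy-4-(methoxymethoxy)-3,6-dimethylbenzoate
Conditions: MOMCl (1.1 equiv), iPr2NEt (1.5 equiv), CH2Cl2, 0 °C to rt
Reagents that add atoms: chloromethyl methyl ether, COCCl
Why: Selective phenol protection, because the C2' hydroxyl is locked in a hydrogen bond to the ester carbonyl and crowded by C3'–CH3, so with an amine base only the C4' hydroxyl is alkylated.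

Step 7
Reactants: 13 benzyl 2-hydroxy-4-(methoxymethoxy)-3,6-dimethylbenzoate
Product: 14 benzyl 2-(benzyloxy)-4-(methoxymethoxy)-3,6-dimethylbenzoate
Conditions: BnBr (1.5 equiv), K2CO3 (3 equiv), DMF, 60 °C
Reagents that add atoms: benzyl bromide, BrCc1ccccc1
Why: Williamson ether synthesis, in which carbonate in warm DMF breaks the chelate and benzylates the only phenol left, the MOM acetal being fully base-stable.

Step 8
Reactants: 14 benzyl 2-(benzyloxy)-4-(methoxymethoxy)-3,6-dimethylbenzoate
Product: 15 benzyl 2-(benzyloxy)-4-hydroxy-3,6-dimethylbenzoate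
Conditions: conc. HCl (cat.), MeOH/THF, 45 °C
Reagents that add atoms: none
Why: Acid-catalysed acetal exchange removes the aryl MOM ether, while the benzyl ether and the doubly ortho-substituted benzyl ester are inert to dilute methanolic HCl.

Step 9
Reactants: 10 6-[1-(benzyloxy)-3,5-dioxohexan-2-yl]-2,2-dimethyl-4H-1,3-dioxin-4-one; 15 benzyl 2-(benzyloxy)-4-hydroxy-3,6-dimethylbenzoate
Product: 17 3-(benzyloxy)-4-[(benzyloxy)carbonyl]-2,5-dimethylphenyl 4-[(benzyloxy)methyl]-3,5,7-trioxooctanoate (taken on crude), via acylketene 16 (not isolated)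
Conditions: 15 (1.3 equiv), toluene (0.2 M), 110 °C, about 1 h, N2 sweep to carry off acetone
Reagents that add atoms: none
Why: Thermal retro-hetero-Diels–Alder cleavage of the dioxinone gives acylketene 16, which phenols capture at the unhindered ketene carbon, and a concentrated solution with a modest excess of 15 should let this capture beat internal capture by a chain enol.

Step 10
Reactants: 17 3-(benzyloxy)-4-[(benzyloxy)carbonyl]-2,5-dimethylphenyl 4-[(benzyloxy)methyl]-3,5,7-trioxooctanoate
Product: 19 benzyl 2-(benzyloxy)-4-({3-[(benzyloxy)methyl]-2,4-dihydroxy-6-methylbenzoyl}oxy)-3,6-dimethylbenzoate, via cyclic aldol 18 (not isolated)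
Conditions: Et3N (2 equiv), CH2Cl2 (0.05 M), 0 °C to rt; then AcOH (4 equiv), rt
Reagents that add atoms: none
Why: Et3N reversibly enolises the chain, and the carbon between the aryl ester and the C3 ketone (chain C2, future ring A C1) adds to the C7 methyl ketone (future C6) to give cyclic aldol 18, which loses water by E1cB and tautomerises at C3 and C5 to the 2,4-diol, after which AcOH protonates the phenoxides and finishes any lagging dehydration. The closest known reaction type is the biomimetic aldol aromatisation of 3,5,7-triketo esters generated from dioxinone-derived acylketenes, the laboratory counterpart of orsellinate formation. Ring A closes in a 6-(enolendo)-exo-trig mode and only the C1–C6 bond is new. No stereocentre survives, because chain C4 and the two transient centres of 18 all become sp2. The selectivity required is C-attack on C7 in preference to attack of the C5 enol oxygen or of chain C6 on the aryl ester (both would expel 15) and to β-loss of benzyl alcohol. It is secured by the enolised β-keto ester, whose ester carbonyl is part of the enolate and thus a poor electrophile, by the methyl ketone being the least hindered carbonyl, by a non-nucleophilic amine in a cold aprotic medium, by the benzyloxymethyl carbon only ever being a doubly stabilised enolate, by a weak acid that does not ionise the benzylic ether lying between two free phenols, and by aromatisation, which makes the aldol path irreversible.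

Step 11
Reactants: 19 benzyl 2-(benzyloxy)-4-({3-[(benzyloxy)methyl]-2,4-dihydroxy-6-methylbenzoyl}oxy)-3,6-dimethylbenzoate
Product: 20 benzyl 2-(benzyloxy)-4-({3-[(benzyloxy)methyl]-2,4-dimethoxy-6-methylbenzoyl}oxy)-3,6-dimethylbenzoate
Conditions: MeI (6 equiv), K2CO3 (4 equiv), DMF, rt to 40 °C, run directly after step 10
Reagents that add atoms: iodomethane, CI
Why: Williamson O-methylation of the only two acidic O–H groups in 19, at a near-ambient temperature that spares the aryl ester and the benzyloxymethyl arm, which ionises far less readily once both ortho oxygens are capped.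

Step 12
Reactants: 20 benzyl 2-(benzyloxy)-4-({3-[(benzyloxy)methyl]-2,4-dimethoxy-6-methylbenzoyl}oxy)-3,6-dimethylbenzoate
Product: 21 2-hydroxy-4-{[3-(hydroxymethyl)-2,4-dimethoxy-6-methylbenzoyl]oxy}-3,6-dimethylbenzoic acid (CNP0372912.0)
Conditions: H2 (1 atm), 10% Pd/C, EtOAc, rt, stopped after uptake of 3 equiv H2
Reagents that add atoms: none
Why: Catalytic hydrogenolysis cleaves the three unsubstituted PhCH2–O bonds, whose phenyl rings bind flat to the metal, whereas the C3–CH2–O bond of ring A sits between two methoxy groups on a pentasubstituted ring that adsorbs poorly, and a neutral aprotic solvent offers no benzylic cation pathway.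

Compound list
1 | 2,2,6-trimethyl-4H-1,3-dioxin-4-one | CC1=CC(=O)OC(C)(C)O1 | starting material
2 | benzyl chloromethyl ether | ClCOCc1ccccc1 | starting material
3 | lithium 2,2-dimethyl-6-methylidene-1,3-dioxin-4-olate (dienolate of 1, not isolated) | [Li+].[O-]C1=CC(=C)OC(C)(C)O1 | intermediate
4 | 6-[2-(benzyloxy)ethyl]-2,2-dimethyl-4H-1,3-dioxin-4-one | CC1(C)OC(=O)C=C(CCOCc2ccccc2)O1 | intermediate
5 | ethyl 2-(2-methyl-1,3-dioxolan-2-yl)acetate | CCOC(=O)CC1(C)OCCO1 | starting material
6 | 2-(2-methyl-1,3-dioxolan-2-yl)acetic acid | OC(=O)CC1(C)OCCO1 | intermediate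
7 | 1-(1H-imidazol-1-yl)-2-(2-methyl-1,3-dioxolan-2-yl)ethan-1-one (not isolated) | O=C(CC1(C)OCCO1)n2ccnc2 | intermediate
8 | lithium 6-[2-(benzyloxy)ethylidene]-2,2-dimethyl-1,3-dioxin-4-olate (dienolate of 4, geometry not defined, not isolated) | [Li+].[O-]C1=CC(=CCOCc2ccccc2)OC(C)(C)O1 | intermediate
9 | 6-[1-(benzyloxy)-4-(2-methyl-1,3-dioxolan-2-yl)-3-oxobutan-2-yl]-2,2-dimethyl-4H-1,3-dioxin-4-one (racemic, enolisable) | CC1(CC(=O)C(COCc2ccccc2)C3=CC(=O)OC(C)(C)O3)OCCO1 | intermediate
10 | 6-[1-(benzyloxy)-3,5-dioxohexan-2-yl]-2,2-dimethyl-4H-1,3-dioxin-4-one (racemic, enolisable) | CC(=O)CC(=O)C(COCc1ccccc1)C2=CC(=O)OC(C)(C)O2 | intermediate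
11 | 2,4-dihydroxy-3,6-dimethylbenzoic acid | Cc1cc(O)c(C)c(O)c1C(=O)O | starting material
12 | benzyl 2,4-dihydroxy-3,6-dimethylbenzoate | Cc1cc(O)c(C)c(O)c1C(=O)OCc2ccccc2 | intermediate
13 | benzyl 2-hydroxy-4-(methoxymethoxy)-3,6-dimethylbenzoate | COCOc1cc(C)c(C(=O)OCc2ccccc2)c(O)c1C | intermediate
14 | benzyl 2-(benzyloxy)-4-(methoxymethoxy)-3,6-dimethylbenzoate | COCOc1cc(C)c(C(=O)OCc2ccccc2)c(OCc3ccccc3)c1C | intermediate
15 | benzyl 2-(benzyloxy)-4-hydroxy-3,6-dimethylbenzoate | Oc1cc(C)c(C(=O)OCc2ccccc2)c(OCc3ccccc3)c1C | intermediate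
16 | 4-[(benzyloxy)methyl]-3,5,7-trioxooct-1-en-1-one (acylketene, not isolated) | CC(=O)CC(=O)C(COCc1ccccc1)C(=O)C=C=O | intermediate
17 | 3-(benzyloxy)-4-[(benzyloxy)carbonyl]-2,5-dimethylphenyl 4-[(benzyloxy)methyl]-3,5,7-trioxooctanoate (racemic, enolisable) | CC(=O)CC(=O)C(COCc1ccccc1)C(=O)CC(=O)Oc2cc(C)c(C(=O)OCc3ccccc3)c(OCc4ccccc4)c2C | intermediate
18 | 3-(benzyloxy)-4-[(benzyloxy)carbonyl]-2,5-dimethylphenyl 3-[(benzyloxy)methyl]-6-hydroxy-6-methyl-2,4-dioxocyclohexane-1-carboxylate (diastereomer and tautomer mixture, not isolated) | CC1(O)CC(=O)C(COCc2ccccc2)C(=O)C1C(=O)Oc3cc(C)c(C(=O)OCc4ccccc4)c(OCc5ccccc5)c3C | intermediate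
19 | benzyl 2-(benzyloxy)-4-({3-[(benzyloxy)methyl]-2,4-dihydroxy-6-methylbenzoyl}oxy)-3,6-dimethylbenzoate | Cc1cc(O)c(COCc2ccccc2)c(O)c1C(=O)Oc3cc(C)c(C(=O)OCc4ccccc4)c(OCc5ccccc5)c3C | intermediate
20 | benzyl 2-(benzyloxy)-4-({3-[(benzyloxy)methyl]-2,4-dimethoxy-6-methylbenzoyl}oxy)-3,6-dimethylbenzoate | COc1cc(C)c(C(=O)Oc2cc(C)c(C(=O)OCc3ccccc3)c(OCc4ccccc4)c2C)c(OC)c1COCc5ccccc5 | intermediate
21 | 2-hydroxy-4-{[3-(hydroxymethyl)-2,4-dimethoxy-6-methylbenzoyl]oxy}-3,6-dimethylbenzoic acid | COc1cc(C)c(C(=O)Oc2cc(C)c(C(=O)O)c(O)c2C)c(OC)c1CO | target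

Total step count: 12. Longest linear sequence: 8 (steps 5 to 12).

Steps most likely to fail

Step 10 (key step). The aldol closure may be outrun by acyl transfer within the chain that expels the ring B phenol, or by β-elimination of benzyl alcohol from the enolised chain.

The fallback sets out from 10 and comes back at 20. It closes ring A on an ester that cannot leave and makes the depside bond afterwards on the aromatic acid.
- Heating 10 with 2-(trimethylsilyl)ethanol in toluene at 110 °C should give 2-(trimethylsilyl)ethyl 4-[(benzyloxy)methyl]-3,5,7-trioxooctanoate F1.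
- Cs2CO3 in THF followed by AcOH should aromatise it to 2-(trimethylsilyl)ethyl 3-[(benzyloxy)methyl]-2,4-dihydroxy-6-methylbenzoate F2.
- MeI and K2CO3 in DMF should give 2-(trimethylsilyl)ethyl 3-[(benzyloxy)methyl]-2,4-dimethoxy-6-methylbenzoate F3.
- Bu4NF in THF should release 3-[(benzyloxy)methyl]-2,4-dimethoxy-6-methylbenzoic acid F4.
- 1-Chloro-N,N,2-trimethylprop-1-en-1-amine in CH2Cl2 should convert it under neutral conditions into 3-[(benzyloxy)methyl]-2,4-dimethoxy-6-methylbenzoyl chloride F5.
- The sodium phenoxide of 15 (NaH, THF, 0 °C to rt) should then be acylated by F5 to give 20.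

Step 3. Dienolate 8 may lose benzyl oxide by β-elimination, or be quenched by proton transfer, before it is acylated.

The fallback sets out from 1 (as its dienolate 3) and from 7, and comes back at 9. It reverses the order of the two C–C bond formations, so that the carbon carrying the benzyloxymethyl group is only ever a doubly stabilised enolate.
- Dienolate 3 (LiN(SiMe3)2, THF, −78 °C) should be acylated by 7 to give 2,2-dimethyl-6-[3-(2-methyl-1,3-dioxolan-2-yl)-2-oxopropyl]-4H-1,3-dioxin-4-one F6.
- Its sodium enolate (NaH, THF, 0 °C, a tight ion pair that favours C- over O-alkylation) should then be alkylated with 2 to give 9.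
- This path also bypasses step 1.

Step 12. Hydrogenolysis may take place at the wrong C–O bond of the ring A bis-benzylic ether, or the liberated benzylic alcohol may be reduced further to a methyl group.

The fallback sets out from 20 and comes back at 21. It keeps the ring A CH2–O bond away from the metal altogether.
- DDQ in CH2Cl2/H2O should abstract hydride from the ring A benzylic CH2, the only one activated by two ortho methoxy groups. Hydrolysis of the oxocarbenium ion should then give benzyl 2-(benzyloxy)-4-[(3-formyl-2,4-dimethoxy-6-methylbenzoyl)oxy]-3,6-dimethylbenzoate F7.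
- H2 over 10% Pd/C in EtOAc should remove the two ring B benzyl groups to give 4-[(3-formyl-2,4-dimethoxy-6-methylbenzoyl)oxy]-2-hydroxy-3,6-dimethylbenzoic acid F8.
- NaBH4 in THF/MeOH at 0 °C should reduce the aldehyde to 21 without touching the hindered depside ester.

Further compounds
F1 | step 10 | 2-(trimethylsilyl)ethyl 4-[(benzyloxy)methyl]-3,5,7-trioxooctanoate | CC(=O)CC(=O)C(COCc1ccccc1)C(=O)CC(=O)OCC[Si](C)(C)C
F2 | step 10 | 2-(trimethylsilyl)ethyl 3-[(benzyloxy)methyl]-2,4-dihydroxy-6-methylbenzoate | Cc1cc(O)c(COCc2ccccc2)c(O)c1C(=O)OCC[Si](C)(C)C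
F3 | step 10 | 2-(trimethylsilyl)ethyl 3-[(benzyloxy)methyl]-2,4-dimethoxy-6-methylbenzoate | COc1cc(C)c(C(=O)OCC[Si](C)(C)C)c(OC)c1COCc2ccccc2
F4 | step 10 | 3-[(benzyloxy)methyl]-2,4-dimethoxy-6-methylbenzoic acid | COc1cc(C)c(C(=O)O)c(OC)c1COCc2ccccc2
F5 | step 10 | 3-[(benzyloxy)methyl]-2,4-dimethoxy-6-methylbenzoyl chloride | COc1cc(C)c(C(=O)Cl)c(OC)c1COCc2ccccc2
F6 | step 3 | 2,2-dimethyl-6-[3-(2-methyl-1,3-dioxolan-2-yl)-2-oxopropyl]-4H-1,3-dioxin-4-one | CC1(CC(=O)CC2=CC(=O)OC(C)(C)O2)OCCO1
F7 | step 12 | benzyl 2-(benzyloxy)-4-[(3-formyl-2,4-dimethoxy-6-methylbenzoyl)oxy]-3,6-dimethylbenzoate | COc1cc(C)c(C(=O)Oc2cc(C)c(C(=O)OCc3ccccc3)c(OCc4ccccc4)c2C)c(OC)c1C=O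
F8 | step 12 | 4-[(3-formyl-2,4-dimethoxy-6-methylbenzoyl)oxy]-2-hydroxy-3,6-dimethylbenzoic acid | COc1cc(C)c(C(=O)Oc2cc(C)c(C(=O)O)c(O)c2C)c(OC)c1C=O
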